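**Retrosynthetic overview**

1. Ring letters: A = 4-hydroxy-3-methoxyphenyl; B and C = benzo ring and dihydrofuran ring (O1, C2, C3, C3a, C7a) of the benzofuran that carries ring A; D and E = dihydrofuran ring (O1', C2', C3', C3a', C7a') and benzo ring of the benzofuran that carries the (E)-3-hydroxypropenyl chain. The target comes from an all-cis triester by one base equilibration (C3 and C3' to trans), reduction of three esters and desilylation.
2. Ring C is closed last, through the C2–C3 bond: stereoselective 1,5 C–H insertion of a dirhodium carbene at C3 into the O–CH2 group that links ring A to the oxygen of ring B. The precursor has neither a ring nor a stereocentre at this site.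
3. Enabling feature: C2 is both benzylic to ring A and bound to O1, so its C–H bond is hydridic and lies 1,5 to C3. C3 carries CH2OH, which at the ester oxidation level makes C3 a donor/acceptor carbene carbon (donor ring B, acceptor CO2Et).
4. Ring D is closed earlier by the same reaction on a linear A–B–E bis(benzyl ether). Iodine on ring E and bromine on ring B time the two diazo installations (aryl iodide coupling first; bromine-to-iodine exchange and second coupling later).
5. The linear ether comes from vanillin, 5-bromovanillin and 5-iodovanillin by two Mitsunobu etherifications and one Wittig olefination. Ring order: rings A, B and E are bought, ring D forms in step 8, ring C in step 11.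

Key step: step 11

Assumption: Rh2(R-PTTL)4 is taken, by analogy with simpler 2-(benzyloxy)aryl diazoacetates, to select the benzylic hydrogen that leads to the 2S (and 2'S) centre; if the sense were the opposite, the same route would be run with Rh2(S-PTTL)4.

**Route**

Step 1
Reactants: 1 vanillin
Product: 2 3-methoxy-4-(triisopropylsilyloxy)benzaldehyde
Conditions: TIPSCl, imidazole, DMF, rt
Reagents that add atoms: chlorotriisopropylsilane, CC(C)[Si](Cl)(C(C)C)C(C)C
Why: Imidazole-promoted silylation of the phenol puts a hydride-stable, fluoride-labile group on the ring A oxygen, which must stay masked until the end so that C2 cannot ionise to a para-quinone methide.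

Step 2
Reactants: 2 3-methoxy-4-(triisopropylsilyloxy)benzaldehyde
Product: 3 [3-methoxy-4-(triisopropylsilyloxy)phenyl]methanol
Conditions: NaBH4, MeOH, 0 °C
Reagents that add atoms: none
Why: Borohydride reduction of the aryl aldehyde gives the benzylic alcohol and leaves the aryl silyl ether untouched.

Step 3
Reactants: 3 [3-methoxy-4-(triisopropylsilyloxy)phenyl]methanol; 4 5-bromovanillin
Product: 5 3-bromo-5-methoxy-4-{[3-methoxy-4-(triisopropylsilyloxy)benzyl]oxy}benzaldehyde
Conditions: PPh3, DIAD, THF, 0 °C to rt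
Reagents that add atoms: none
Why: Mitsunobu etherification; the acidic para-formyl phenol 4 is O-alkylated by the phosphonium-activated primary benzylic alcohol under neutral conditions, which avoids a labile para-silyloxybenzyl halide and base-induced silyl loss.

Step 4
Reactants: 5 3-bromo-5-methoxy-4-{[3-methoxy-4-(triisopropylsilyloxy)benzyl]oxy}benzaldehyde
Product: 6 (3-bromo-5-methoxy-4-{[3-methoxy-4-(triisopropylsilyloxy)benzyl]oxy}phenyl)methanol
Conditions: NaBH4, THF/MeOH, 0 °C
Reagents that add atoms: none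
Why: Borohydride reduction of the aldehyde to the benzylic alcohol is chemoselective in the presence of the aryl bromide, the benzyl ether and the silyl ether.

Step 5
Reactants: 7 5-iodovanillin; 8 ethyl (triphenylphosphoranylidene)acetate
Product: 9 ethyl (E)-3-(4-hydroxy-3-iodo-5-methoxyphenyl)acrylate
Conditions: toluene, 100 °C
Reagents that add atoms: none
Why: Wittig olefination with a stabilised ylide should give the E-cinnamate (thermodynamic control of the oxaphosphetane) and tolerates the free phenol and the aryl iodide.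

Step 6
Reactants: 6 (3-bromo-5-methoxy-4-{[3-methoxy-4-(triisopropylsilyloxy)benzyl]oxy}phenyl)methanol; 9 ethyl (E)-3-(4-hydroxy-3-iodo-5-methoxyphenyl)acrylate
Product: 10 ethyl (E)-3-{4-[(3-bromo-5-methoxy-4-{[3-methoxy-4-(triisopropylsilyloxy)benzyl]oxy}benzyl)oxy]-3-iodo-5-methoxyphenyl}acrylate
Conditions: PPh3, DIAD, THF, 0 °C to rt
Reagents that add atoms: none
Why: A second Mitsunobu etherification joins the acidic iodophenol 9 to the primary benzylic alcohol 6 and completes the achiral A–B–E chain with iodine on ring E and bromine on ring B.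

Step 7
Reactants: 10 ethyl (E)-3-{4-[(3-bromo-5-methoxy-4-{[3-methoxy-4-(triisopropylsilyloxy)benzyl]oxy}benzyl)oxy]-3-iodo-5-methoxyphenyl}acrylate; 11 ethyl diazoacetate
Product: 12 ethyl (E)-3-{4-[(3-bromo-5-methoxy-4-{[3-methoxy-4-(triisopropylsilyloxy)benzyl]oxy}benzyl)oxy]-3-(1-diazo-2-ethoxy-2-oxoethyl)-5-methoxyphenyl}acrylate
Conditions: Pd(PPh3)4 (5 mol%), Ag2CO3 (0.5 equiv), Et3N, toluene, rt
Reagents that add atoms: none
Why: Palladium-catalysed cross-coupling of an aryl iodide with the C–H bond of an acceptor diazo compound, with the diazo group retained; oxidative addition at room temperature takes the C–I bond of ring E and spares the C–Br bond of ring B, and the donor-conjugated cinnamate is a poor dipolarophile for the diazo groups.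

Step 8
Reactants: 12 ethyl (E)-3-{4-[(3-bromo-5-methoxy-4-{[3-methoxy-4-(triisopropylsilyloxy)benzyl]oxy}benzyl)oxy]-3-(1-diazo-2-ethoxy-2-oxoethyl)-5-methoxyphenyl}acrylate
Product: 13 ethyl (2S,3R)-2-(3-bromo-5-methoxy-4-{[3-methoxy-4-(triisopropylsilyloxy)benzyl]oxy}phenyl)-5-[(E)-3-ethoxy-3-oxoprop-1-enyl]-7-methoxy-2,3-dihydrobenzofuran-3-carboxylate (2,3-cis)
Conditions: Rh2(R-PTTL)4 (dirhodium tetrakis[N-phthaloyl-(R)-tert-leucinate], 1 mol%), toluene, −78 to −40 °C
Reagents that add atoms: none
Why: Enantioselective intramolecular 1,5 C–H insertion of a dirhodium donor/acceptor carbene into the benzylic O–CH2 group of ring B closes ring D; C2' (S) is set by the catalyst's choice between the two enantiotopic hydrogens and C3' arises 2,3-cis (R) from the compact transition state, to be equilibrated in step 12, while the aryl bromide, the silyl ether and the electron-poor cinnamate are inert to the carbene.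

Step 9
Reactants: 13 ethyl (2S,3R)-2-(3-bromo-5-methoxy-4-{[3-methoxy-4-(triisopropylsilyloxy)benzyl]oxy}phenyl)-5-[(E)-3-ethoxy-3-oxoprop-1-enyl]-7-methoxy-2,3-dihydrobenzofuran-3-carboxylate
Product: 14 ethyl (2S,3R)-5-[(E)-3-ethoxy-3-oxoprop-1-enyl]-2-(3-iodo-5-methoxy-4-{[3-methoxy-4-(triisopropylsilyloxy)benzyl]oxy}phenyl)-7-methoxy-2,3-dihydrobenzofuran-3-carboxylate
Conditions: CuI (10 mol%), trans-N,N'-dimethylcyclohexane-1,2-diamine (20 mol%), NaI (2 equiv), 1,4-dioxane, 110 °C
Reagents that add atoms: sodium iodide, [Na+].[I-]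
Why: Copper-catalysed aromatic Finkelstein reaction, driven by precipitation of NaBr in dioxane, turns the ring B bromide into the iodide needed for the second diazo coupling; it tolerates esters and ethers, and any partial epimerisation at C3' is harmless because step 12 equilibrates that centre.

Step 10
Reactants: 14 ethyl (2S,3R)-5-[(E)-3-ethoxy-3-oxoprop-1-enyl]-2-(3-iodo-5-methoxy-4-{[3-methoxy-4-(triisopropylsilyloxy)benzyl]oxy}phenyl)-7-methoxy-2,3-dihydrobenzofuran-3-carboxylate; 11 ethyl diazoacetate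
Product: 15 ethyl (2S,3R)-2-[3-(1-diazo-2-ethoxy-2-oxoethyl)-5-methoxy-4-{[3-methoxy-4-(triisopropylsilyloxy)benzyl]oxy}phenyl]-5-[(E)-3-ethoxy-3-oxoprop-1-enyl]-7-methoxy-2,3-dihydrobenzofuran-3-carboxylate
Conditions: Pd(PPh3)4 (5 mol%), Ag2CO3 (0.5 equiv), Et3N, toluene, rt
Reagents that add atoms: none
Why: The same palladium-catalysed coupling of an aryl iodide with the diazoacetate C–H bond as in step 7, now at ring B, places the carbene precursor ortho to the O–CH2 group that leads to ring A; the mild base does not disturb the ring D ester.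

Step 11
Reactants: 15 ethyl (2S,3R)-2-[3-(1-diazo-2-ethoxy-2-oxoethyl)-5-methoxy-4-{[3-methoxy-4-(triisopropylsilyloxy)benzyl]oxy}phenyl]-5-[(E)-3-ethoxy-3-oxoprop-1-enyl]-7-methoxy-2,3-dihydrobenzofuran-3-carboxylate
Product: 16 ethyl (2S,3R)-2-{(2S,3R)-3-(ethoxycarbonyl)-7-methoxy-2-[3-methoxy-4-(triisopropylsilyloxy)phenyl]-2,3-dihydrobenzofuran-5-yl}-5-[(E)-3-ethoxy-3-oxoprop-1-enyl]-7-methoxy-2,3-dihydrobenzofuran-3-carboxylate (both dihydrofuran rings 2,3-cis)
Conditions: Rh2(R-PTTL)4 (2 mol%), toluene, −78 to −40 °C, slow addition of 15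
Reagents that add atoms: none
Why: Rh2(R-PTTL)4 takes N2 out of 15 and gives a donor/acceptor dirhodium carbene at C3 (donor ring B, acceptor CO2Et), which inserts through a three-centre, hydride-transfer-like transition state into one of the two diastereotopic hydrogens of the O–CH2 group between O1 and ring A, so that the C2–C3 bond and ring C form in one event. The closest known reaction type is the enantioselective intramolecular 1,5 C–H insertion of 2-(benzyloxy)aryl diazoacetates to cis-2-aryl-2,3-dihydrobenzofuran-3-carboxylates under dirhodium tetrakis(N-phthaloyl-tert-leucinate) catalysis, including 7-alkoxy cases with the same flanking methoxy group. Ring C closes as a five-membered ring by 1,5 insertion (carbene carbon C3 onto C2–H, with C3a, C7a and O1 as the tether). C2 is set by the catalyst, whose phthalimido wall selects the pro-stereogenic hydrogen (expected 2S), and C3 follows from the compact insertion transition state as 2,3-cis (3R), a centre that step 12 may equilibrate freely. The step needs site selectivity for this C–H bond over the methoxy groups, the cinnamate alkene and bimolecular carbene decay; this is secured by the 1,5 geometry, the double activation of the C–H bond (benzylic to the electron-rich ring A and alpha to oxygen), the electron-poor 1,2-disubstituted alkene, low temperature and slow addition. It also needs catalyst control beside a chiral ring D, which is expected because C2' and C3' sit meta to the carbene on ring B and far from the reacting atoms; since steps 8 and 11 use the same catalyst, a mis-selection in either step ends in a diastereomer that chromatography removes, so the enantiomeric purity of the matched product should be raised.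

Step 12
Reactants: 16 all-cis triester
Product: 17 ethyl (2S,3S)-2-{(2S,3S)-3-(ethoxycarbonyl)-7-methoxy-2-[3-methoxy-4-(triisopropylsilyloxy)phenyl]-2,3-dihydrobenzofuran-5-yl}-5-[(E)-3-ethoxy-3-oxoprop-1-enyl]-7-methoxy-2,3-dihydrobenzofuran-3-carboxylate (both rings 2,3-trans)
Conditions: NaOEt (0.3 equiv), EtOH/THF, 0 °C to rt; AcOH quench
Reagents that add atoms: none
Why: Thermodynamic epimerisation through the ester enolates at C3 and C3' funnels both cis rings (and any stray cis/trans mixture) into the 2,3-trans esters, which relieve the aryl/ester eclipsing; C2 and C2' are not acidic, the ethoxide matches the esters, ring opening by beta-elimination is the stereoelectronically disfavoured reverse of a 5-endo closure, and the silyl ether keeps ring A from forming a para-quinone methide.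

Step 13
Reactants: 17 all-trans triester
Product: 18 (E)-3-{(2S,3R)-3-(hydroxymethyl)-2-[(2S,3R)-3-(hydroxymethyl)-7-methoxy-2-[3-methoxy-4-(triisopropylsilyloxy)phenyl]-2,3-dihydrobenzofuran-5-yl]-7-methoxy-2,3-dihydrobenzofuran-5-yl}prop-2-en-1-ol
Conditions: i-Bu2AlH (9 equiv), CH2Cl2, −78 to 0 °C; aq. KNaC4H4O6 work-up
Reagents that add atoms: none
Why: Hydride reduction of all three esters with i-Bu2AlH gives the two primary alcohols and, by clean 1,2-reduction of the cinnamate, the E-allylic alcohol; the stereocentres are untouched (the descriptor at C3 and C3' changes from S to R only because the CIP priorities change).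

Step 14
Reactants: 18 silyl-protected triol
Product: 19 (E)-3-{(2S,3R)-2-[(2S,3R)-2-(4-hydroxy-3-methoxyphenyl)-3-(hydroxymethyl)-7-methoxy-2,3-dihydrobenzofuran-5-yl]-3-(hydroxymethyl)-7-methoxy-2,3-dihydrobenzofuran-5-yl}prop-2-en-1-ol (target)
Conditions: Bu4NF, AcOH (1:1), THF, 0 °C
Reagents that add atoms: none
Why: Fluoride-mediated cleavage of the aryl silyl ether frees the ring A phenol; the acetic acid buffer keeps the liberated para-hydroxybenzyl aryl ether away from base, and the allylic alcohol and both trans rings are inert.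

**Compound list**

1 | vanillin (4-hydroxy-3-methoxybenzaldehyde) | COc1cc(C=O)ccc1O | starting material
2 | 3-methoxy-4-(triisopropylsilyloxy)benzaldehyde | COc1cc(C=O)ccc1O[Si](C(C)C)(C(C)C)C(C)C | intermediate
3 | [3-methoxy-4-(triisopropylsilyloxy)phenyl]methanol | COc1cc(CO)ccc1O[Si](C(C)C)(C(C)C)C(C)C | intermediate
4 | 5-bromovanillin (3-bromo-4-hydroxy-5-methoxybenzaldehyde) | COc1cc(C=O)cc(Br)c1O | starting material
5 | 3-bromo-5-methoxy-4-{[3-methoxy-4-(triisopropylsilyloxy)benzyl]oxy}benzaldehyde | COc1cc(COc2c(Br)cc(C=O)cc2OC)ccc1O[Si](C(C)C)(C(C)C)C(C)C | intermediate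
6 | (3-bromo-5-methoxy-4-{[3-methoxy-4-(triisopropylsilyloxy)benzyl]oxy}phenyl)methanol | COc1cc(COc2c(Br)cc(CO)cc2OC)ccc1O[Si](C(C)C)(C(C)C)C(C)C | intermediate
7 | 5-iodovanillin (4-hydroxy-3-iodo-5-methoxybenzaldehyde) | COc1cc(C=O)cc(I)c1O | starting material
8 | ethyl (triphenylphosphoranylidene)acetate | CCOC(=O)C=P(c1ccccc1)(c1ccccc1)c1ccccc1 | starting material
9 | ethyl (E)-3-(4-hydroxy-3-iodo-5-methoxyphenyl)acrylate | CCOC(=O)/C=C/c1cc(I)c(O)c(OC)c1 | intermediate
10 | ethyl (E)-3-{4-[(3-bromo-5-methoxy-4-{[3-methoxy-4-(triisopropylsilyloxy)benzyl]oxy}benzyl)oxy]-3-iodo-5-methoxyphenyl}acrylate | CCOC(=O)/C=C/c1cc(I)c(OCc2cc(Br)c(OCc3ccc(O[Si](C(C)C)(C(C)C)C(C)C)c(OC)c3)c(OC)c2)c(OC)c1 | intermediate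
11 | ethyl diazoacetate | CCOC(=O)C=[N+]=[N-] | starting material
12 | ethyl (E)-3-{4-[(3-bromo-5-methoxy-4-{[3-methoxy-4-(triisopropylsilyloxy)benzyl]oxy}benzyl)oxy]-3-(1-diazo-2-ethoxy-2-oxoethyl)-5-methoxyphenyl}acrylate | CCOC(=O)/C=C/c1cc(OC)c(OCc2cc(Br)c(OCc3ccc(O[Si](C(C)C)(C(C)C)C(C)C)c(OC)c3)c(OC)c2)c(c1)C(=[N+]=[N-])C(=O)OCC | intermediate
13 | ethyl (2S,3R)-2-(3-bromo-5-methoxy-4-{[3-methoxy-4-(triisopropylsilyloxy)benzyl]oxy}phenyl)-5-[(E)-3-ethoxy-3-oxoprop-1-enyl]-7-methoxy-2,3-dihydrobenzofuran-3-carboxylate (cis) | CC(C)[Si](C(C)C)(C(C)C)Oc1ccc(COc2c(OC)cc(cc2Br)[C@H]3Oc4c(OC)cc(/C=C/C(=O)OCC)cc4[C@H]3C(=O)OCC)cc1OC | intermediate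
14 | ethyl (2S,3R)-5-[(E)-3-ethoxy-3-oxoprop-1-enyl]-2-(3-iodo-5-methoxy-4-{[3-methoxy-4-(triisopropylsilyloxy)benzyl]oxy}phenyl)-7-methoxy-2,3-dihydrobenzofuran-3-carboxylate (cis) | CC(C)[Si](C(C)C)(C(C)C)Oc1ccc(COc2c(OC)cc(cc2I)[C@H]3Oc4c(OC)cc(/C=C/C(=O)OCC)cc4[C@H]3C(=O)OCC)cc1OC | intermediate
15 | ethyl (2S,3R)-2-[3-(1-diazo-2-ethoxy-2-oxoethyl)-5-methoxy-4-{[3-methoxy-4-(triisopropylsilyloxy)benzyl]oxy}phenyl]-5-[(E)-3-ethoxy-3-oxoprop-1-enyl]-7-methoxy-2,3-dihydrobenzofuran-3-carboxylate (cis) | CC(C)[Si](C(C)C)(C(C)C)Oc1ccc(COc2c(OC)cc(cc2C(=[N+]=[N-])C(=O)OCC)[C@H]3Oc4c(OC)cc(/C=C/C(=O)OCC)cc4[C@H]3C(=O)OCC)cc1OC | intermediate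
16 | ethyl (2S,3R)-2-{(2S,3R)-3-(ethoxycarbonyl)-7-methoxy-2-[3-methoxy-4-(triisopropylsilyloxy)phenyl]-2,3-dihydrobenzofuran-5-yl}-5-[(E)-3-ethoxy-3-oxoprop-1-enyl]-7-methoxy-2,3-dihydrobenzofuran-3-carboxylate (cis, cis) | COc1cc([C@H]2Oc3c(OC)cc([C@H]4Oc5c(OC)cc(/C=C/C(=O)OCC)cc5[C@H]4C(=O)OCC)cc3[C@H]2C(=O)OCC)ccc1O[Si](C(C)C)(C(C)C)C(C)C | intermediate
17 | ethyl (2S,3S)-2-{(2S,3S)-3-(ethoxycarbonyl)-7-methoxy-2-[3-methoxy-4-(triisopropylsilyloxy)phenyl]-2,3-dihydrobenzofuran-5-yl}-5-[(E)-3-ethoxy-3-oxoprop-1-enyl]-7-methoxy-2,3-dihydrobenzofuran-3-carboxylate (trans, trans) | COc1cc([C@H]2Oc3c(OC)cc([C@H]4Oc5c(OC)cc(/C=C/C(=O)OCC)cc5[C@@H]4C(=O)OCC)cc3[C@@H]2C(=O)OCC)ccc1O[Si](C(C)C)(C(C)C)C(C)C | intermediate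
18 | (E)-3-{(2S,3R)-3-(hydroxymethyl)-2-[(2S,3R)-3-(hydroxymethyl)-7-methoxy-2-[3-methoxy-4-(triisopropylsilyloxy)phenyl]-2,3-dihydrobenzofuran-5-yl]-7-methoxy-2,3-dihydrobenzofuran-5-yl}prop-2-en-1-ol | COc1cc([C@H]2Oc3c(OC)cc([C@H]4Oc5c(OC)cc(/C=C/CO)cc5[C@@H]4CO)cc3[C@@H]2CO)ccc1O[Si](C(C)C)(C(C)C)C(C)C | intermediate
19 | (E)-3-{(2S,3R)-2-[(2S,3R)-2-(4-hydroxy-3-methoxyphenyl)-3-(hydroxymethyl)-7-methoxy-2,3-dihydrobenzofuran-5-yl]-3-(hydroxymethyl)-7-methoxy-2,3-dihydrobenzofuran-5-yl}prop-2-en-1-ol | COc1cc([C@H]2Oc3c(OC)cc([C@H]4Oc5c(OC)cc(/C=C/CO)cc5[C@@H]4CO)cc3[C@@H]2CO)ccc1O | target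

**Step count**

Total step count: 14. Longest linear sequence: 13 steps (steps 1–4 and 6–14, from vanillin).

**Steps most likely to fail**

Step 11. The catalyst may lose control over the choice between the two diastereotopic benzylic hydrogens in this large substrate, so that C2 forms with poor facial selectivity, or the carbene may decay bimolecularly. The fallback moves the stereocontrol onto a covalently bound auxiliary used with a trans-selective catalyst; it sets out from iodide 14 and comes back to the route at 17. Ethyl (S)-lactate and pyrrolidine (neat, heat) would give (S)-2-hydroxy-1-(pyrrolidin-1-yl)propan-1-one F1. Bromoacetyl bromide and pyridine would give (S)-1-oxo-1-(pyrrolidin-1-yl)propan-2-yl bromoacetate F2. N,N'-Ditosylhydrazine and DBU would turn it into (S)-1-oxo-1-(pyrrolidin-1-yl)propan-2-yl diazoacetate F3. Coupling of this diazoacetate with 14 under the conditions of step 10 would give the lactamide aryldiazoacetate F4. Insertion with the matched antipode of Rh2(DOSP)4 (dirhodium tetrakis[N-(4-dodecylbenzenesulfonyl)prolinate]) in CH2Cl2 at low temperature is expected, by double stereodifferentiation known for this ester class, to give directly the ring C 2,3-trans (2S,3S) lactamide ester F5 (S-lactamide assumed to furnish this configuration). NaOEt in EtOH (conditions of step 12) would then exchange the lactamide ester for the ethyl ester and equilibrate C3', which gives 17.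

Step 10. Oxidative addition and diazo transfer to palladium may be slow at the hindered ortho-alkoxy aryl iodide, and the diazo group may be lost through palladium carbene formation. The fallback builds the diazoester by enolate arylation and diazo transfer; it sets out from bromide 13 (so the halogen exchange of step 9 is bypassed as well) and comes back at 15, or at 17 for any material epimerised on the way. Arylation of the Reformatsky reagent BrZnCH2CO2Et (from zinc and ethyl bromoacetate) with Pd(dba)2 and Q-Phos in THF at rt would give ethyl arylacetate F6. Regitz diazo transfer (4-acetamidobenzenesulfonyl azide, DBU, MeCN) would give 15. To the extent that DBU epimerises C3', the C3'-trans diazoester F7 would form; it would pass through step 11 as the cis-ring-C, trans-ring-D triester F8, which converges with 16 on 17 in step 12.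

Step 6. The redox condensation may stall at the di-ortho-substituted phenol, with the activated benzylic alcohol diverted to alkylation of the hydrazine dicarboxylate. The fallback replaces it by phenoxide alkylation with an isolated halide; it sets out from alcohol 6 and comes back at 10. Appel bromination (CBr4, PPh3, CH2Cl2, 0 °C) would give 3-bromo-5-methoxy-4-{[3-methoxy-4-(triisopropylsilyloxy)benzyl]oxy}benzyl bromide F9, and Williamson etherification of phenol 9 with it (K2CO3, acetone, 50 °C) would give 10.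

**Further compounds**

F1 | step 11 | (S)-2-hydroxy-1-(pyrrolidin-1-yl)propan-1-one | C[C@H](O)C(=O)N1CCCC1
F2 | step 11 | (S)-1-oxo-1-(pyrrolidin-1-yl)propan-2-yl bromoacetate | C[C@H](OC(=O)CBr)C(=O)N1CCCC1
F3 | step 11 | (S)-1-oxo-1-(pyrrolidin-1-yl)propan-2-yl diazoacetate | C[C@H](OC(=O)C=[N+]=[N-])C(=O)N1CCCC1
F4 | step 11 | lactamide aryldiazoacetate (analogue of 15 with the (S)-1-oxo-1-(pyrrolidin-1-yl)propan-2-yl ester at the diazo carbon) | CC(C)[Si](C(C)C)(C(C)C)Oc1ccc(COc2c(OC)cc(cc2C(=[N+]=[N-])C(=O)O[C@@H](C)C(=O)N5CCCC5)[C@H]3Oc4c(OC)cc(/C=C/C(=O)OCC)cc4[C@H]3C(=O)OCC)cc1OC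
F5 | step 11 | ring C 2,3-trans (2S,3S) lactamide ester, ring D cis (2S,3R) ethyl ester | COc1cc([C@H]2Oc3c(OC)cc([C@H]4Oc5c(OC)cc(/C=C/C(=O)OCC)cc5[C@H]4C(=O)OCC)cc3[C@@H]2C(=O)O[C@@H](C)C(=O)N6CCCC6)ccc1O[Si](C(C)C)(C(C)C)C(C)C
F6 | step 10 | ethyl (2S,3R)-2-[3-(2-ethoxy-2-oxoethyl)-5-methoxy-4-{[3-methoxy-4-(triisopropylsilyloxy)benzyl]oxy}phenyl]-5-[(E)-3-ethoxy-3-oxoprop-1-enyl]-7-methoxy-2,3-dihydrobenzofuran-3-carboxylate | CC(C)[Si](C(C)C)(C(C)C)Oc1ccc(COc2c(OC)cc(cc2CC(=O)OCC)[C@H]3Oc4c(OC)cc(/C=C/C(=O)OCC)cc4[C@H]3C(=O)OCC)cc1OC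
F7 | step 10 | C3' epimer of 15 (ring D 2,3-trans, 2S,3S) | CC(C)[Si](C(C)C)(C(C)C)Oc1ccc(COc2c(OC)cc(cc2C(=[N+]=[N-])C(=O)OCC)[C@H]3Oc4c(OC)cc(/C=C/C(=O)OCC)cc4[C@@H]3C(=O)OCC)cc1OC
F8 | step 10 | C3' epimer of 16 (ring C cis 2S,3R; ring D trans 2S,3S) | COc1cc([C@H]2Oc3c(OC)cc([C@H]4Oc5c(OC)cc(/C=C/C(=O)OCC)cc5[C@@H]4C(=O)OCC)cc3[C@H]2C(=O)OCC)ccc1O[Si](C(C)C)(C(C)C)C(C)C
F9 | step 6 | 3-bromo-5-methoxy-4-{[3-methoxy-4-(triisopropylsilyloxy)benzyl]oxy}benzyl bromide | COc1cc(COc2c(Br)cc(CBr)cc2OC)ccc1O[Si](C(C)C)(C(C)C)C(C)C
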